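**Plan**

- Retrosynthesis: C2–Br is traced back to a C2 carboxyl group (ipso-bromodecarboxylation) and C3–Br to C3–H. The indole is then cut at N1–C7a (vinyl nitrene C–H amination) and at C2=C3 (aldol condensation), which leads to 4-bromobenzaldehyde and ethyl azidoacetate.
- Forward: the condensation joins C2 to C3, thermolysis of the azidoacrylate closes the pyrrole ring onto the bromobenzene ring, and ester hydrolysis followed by two equivalents of electrophilic bromine completes C2 and C3.
- Enabling feature: C6–Br lies para to C3a, so the benzene ring can come from a 4-bromophenyl group whose two ortho C–H carbons (either becomes C7a) are equivalent. N1–C7a closure can therefore give only the 6-bromoindole.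
- Stereochemistry: the target is planar and has no stereocentre. The only stereo element on the way, the Z alkene of the azidoacrylate, vanishes on aromatisation.

Key step: step 2

Assumption: the target is achiral, so the request for a single enantiomer is met trivially and only regiochemistry has to be controlled.

**Route**

Step 1
Reactants: 1 4-bromobenzaldehyde; 2 ethyl azidoacetate
Product: 4 ethyl (Z)-2-azido-3-(4-bromophenyl)prop-2-enoate, via aldol adduct 3 (not isolated)
Conditions: NaOEt (4 equiv), 2 (4 equiv), EtOH, −10 → 0 °C; cold aq NH4Cl; product kept below 30 °C
Reagents that add atoms: none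
Why: Knoevenagel-type aldol condensation (first stage of the Hemetsberger–Knittel sequence), in which the azidoacetate enolate adds to the non-enolisable aldehyde to give 3 and E1cB loss of hydroxide should deliver the conjugated Z alkene (aryl trans to ester, the thermodynamic isomer), while the cold ethoxide/ethanol medium matches the ester and keeps base-induced loss of N2 from 2 slow.

Step 2
Reactants: 4 ethyl (Z)-2-azido-3-(4-bromophenyl)prop-2-enoate
Product: 7 ethyl 6-bromo-1H-indole-2-carboxylate, via 2H-azirine ester 5 (not isolated), via 7aH-indole ester 6 (not isolated)
Conditions: xylenes, reflux (ca. 140 °C), slow addition of 4 as a dilute solution (final ca. 0.05 M), 2–4 h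
Reagents that add atoms: none
Why: Hemetsberger–Knittel indole synthesis: heating expels N2 from the vinyl azide and gives a singlet vinyl nitrene that is in equilibrium with 2H-azirine 5. The five-atom unit N–C2=C3–C3a=C7a (indole numbering) then closes by 1,5-electrocyclisation, which forms the N1–C7a bond and the pyrrole ring as 7aH-indole 6, and a 1,5-hydrogen shift from C7a to nitrogen restores aromaticity to give 7. The closest known reaction type is the thermal cyclisation of ethyl 2-azido-3-arylacrylates to indole-2-carboxylates, which is routine for para-substituted aryl groups. No stereocentre is formed; the Z geometry of 4 places nitrogen next to the ring, and the azirine equilibrium would correct an E isomer in any case. The one selectivity needed is the site of amination, and symmetry secures it: both ortho carbons of the 4-bromophenyl ring are equivalent, so only the 6-bromo isomer can form. The C–Br bond is inert to metal-free thermolysis, and slow addition at high dilution should suppress bimolecular nitrene reactions.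

Step 3
Reactants: 7 ethyl 6-bromo-1H-indole-2-carboxylate
Product: 9 6-bromo-1H-indole-2-carboxylic acid, via lithium carboxylate 8 (not isolated)
Conditions: LiOH·H2O (3 equiv), THF/H2O 3:1, 45 °C; then 1 M HCl to pH 2
Reagents that add atoms: lithium hydroxide (supplies the oxygen of the acid OH), [Li+].[OH-]
Why: Saponification by the BAc2 mechanism gives lithium carboxylate 8, from which acidification should precipitate 9, the aryl bromide and the indole N–H being inert to aqueous hydroxide and indole-2-carboxylic acids not losing CO2 at this temperature.

Step 4
Reactants: 9 6-bromo-1H-indole-2-carboxylic acid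
Product: 11 2,3,6-tribromo-1H-indole, via 3,6-dibromo acid 10 (not isolated)
Conditions: NBS (2.1 equiv, two portions), DMF, 0 °C → rt, dark; aq Na2S2O3/NaHCO3
Reagents that add atoms: N-bromosuccinimide, O=C1CCC(=O)N1Br
Why: Electrophilic aromatic bromination followed by ipso-bromodecarboxylation (ionic halodecarboxylation, known for pyrrole- and indole-2-carboxylic acids), in which the first equivalent of NBS should brominate C3, the most nucleophilic carbon, to give 10, the second should attack C2 ipso to the carboxyl group, whose loss as CO2 from the σ-complex restores the indole, and the bromine-deactivated benzo ring should not compete at two equivalents.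

**Compound list**

1 | 4-bromobenzaldehyde | O=Cc1ccc(Br)cc1 | starting material
2 | ethyl azidoacetate | CCOC(=O)CN=[N+]=[N-] | starting material
3 | ethyl 2-azido-3-(4-bromophenyl)-3-hydroxypropanoate (racemic mixture of diastereomers, not isolated) | CCOC(=O)C(N=[N+]=[N-])C(O)c1ccc(Br)cc1 | intermediate
4 | ethyl (Z)-2-azido-3-(4-bromophenyl)prop-2-enoate | CCOC(=O)/C(N=[N+]=[N-])=C/c1ccc(Br)cc1 | intermediate
5 | ethyl 2-(4-bromophenyl)-2H-azirine-3-carboxylate (racemic, not isolated) | CCOC(=O)C1=NC1c1ccc(Br)cc1 | intermediate
6 | ethyl 6-bromo-7aH-indole-2-carboxylate (racemic, not isolated) | CCOC(=O)C1=NC2C=C(Br)C=CC2=C1 | intermediate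
7 | ethyl 6-bromo-1H-indole-2-carboxylate | CCOC(=O)c1cc2ccc(Br)cc2[nH]1 | intermediate
8 | lithium 6-bromo-1H-indole-2-carboxylate (not isolated) | [Li+].[O-]C(=O)c1cc2ccc(Br)cc2[nH]1 | intermediate
9 | 6-bromo-1H-indole-2-carboxylic acid | OC(=O)c1cc2ccc(Br)cc2[nH]1 | intermediate
10 | 3,6-dibromo-1H-indole-2-carboxylic acid (not isolated) | OC(=O)c1[nH]c2cc(Br)ccc2c1Br | intermediate
11 | 2,3,6-tribromo-1H-indole | Brc1ccc2c(Br)c(Br)[nH]c2c1 | target

**Step count**

Total steps: 4. Longest linear sequence: 4 steps (1 → 4 → 7 → 9 → 11).

**Steps most likely to fail**

Step 4 is the riskiest. The NH-indole may be over-oxidised by NBS (a second bromination at C3, then hydrolysis to oxindole-type material), the ipso substitution at C2 may stall after the C3 bromination, and the acid- and light-sensitive 2,3-dihaloindole may decompose during isolation. The product should therefore be worked up cold and neutral, chromatographed on triethylamine-deactivated silica and stored dark and cold. The fallback drops the ipso substitution and installs the C2 bromine by directed lithiation. It sets out from 9, which is protodecarboxylated with catalytic Ag2CO3 and AcOH in DMSO at 120 °C to 6-bromo-1H-indole F1. N-Sulfonylation (NaH, PhSO2Cl, THF) should give 6-bromo-1-(phenylsulfonyl)-1H-indole F2, and bromine in CH2Cl2 should brominate C3 to give 3,6-dibromo-1-(phenylsulfonyl)-1H-indole F3. LDA at −78 °C should deprotonate C2 under the direction of the sulfonyl group without bromine–lithium exchange, and a quench with 1,2-dibromo-1,1,2,2-tetrachloroethane should give 2,3,6-tribromo-1-(phenylsulfonyl)-1H-indole F4. Removal of the sulfonyl group with TBAF in THF comes back to the route at 11.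

Step 1 is second. The strongly basic medium may decompose ethyl azidoacetate and the vinyl azide with loss of N2, and the reaction may stop at the aldol stage, so that little azidoacrylate is obtained. The fallback builds the alkene and the azide separately. It sets out from 1, which a Horner–Wadsworth–Emmons reaction with triethyl phosphonoacetate (NaH, THF) should convert to ethyl (E)-3-(4-bromophenyl)prop-2-enoate F5. Anti addition of bromine in CH2Cl2 should give racemic ethyl (2RS,3SR)-2,3-dibromo-3-(4-bromophenyl)propanoate F6. Sodium azide (3 equiv) in DMF at room temperature should then replace the bromide at C2 and eliminate HBr across C2–C3, as in the standard preparation of α-azido enones and α-azido acrylates from vicinal dibromides. This comes back to the route at 4.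

Step 2 is third. At 140 °C the free nitrene may react intermolecularly or give tar, and conversion may stop at the azirine stage. The fallback replaces the uncatalysed thermolysis by a metal-nitrenoid C–H amination. It sets out from 4, which is treated with catalytic Rh2(O2CC3F7)4 in toluene at 40–60 °C; the rhodium nitrenoid should cyclise onto the ortho carbon well below the temperature at which the free nitrene forms. It comes back to the route at 7 and makes no compound outside the list (F0).

**Further compounds**

F1 | step 4 | 6-bromo-1H-indole | Brc1ccc2cc[nH]c2c1
F2 | step 4 | 6-bromo-1-(phenylsulfonyl)-1H-indole | O=S(=O)(c1ccccc1)n1ccc2ccc(Br)cc21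
F3 | step 4 | 3,6-dibromo-1-(phenylsulfonyl)-1H-indole | O=S(=O)(c1ccccc1)n1cc(Br)c2ccc(Br)cc21
F4 | step 4 | 2,3,6-tribromo-1-(phenylsulfonyl)-1H-indole | O=S(=O)(c1ccccc1)n1c(Br)c(Br)c2ccc(Br)cc21
F5 | step 1 | ethyl (E)-3-(4-bromophenyl)prop-2-enoate | CCOC(=O)/C=C/c1ccc(Br)cc1
F6 | step 1 | ethyl (2RS,3SR)-2,3-dibromo-3-(4-bromophenyl)propanoate (racemic, one enantiomer drawn) | CCOC(=O)[C@@H](Br)[C@@H](Br)c1ccc(Br)cc1
F0 | step 2 | none | none
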